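**Retrosynthetic overview**
1. The furan is the only ring made, and it is made last. Opening its O1–C2 bond (C–O) gives an o‑hydroxybenzyl aryl ketone. Cutting C3–C3a then leads to a ring‑A p‑quinone monoketal and the silyl enol ether of 3,5‑dihydroxyacetophenone (ring B).
2. Key disconnection: the ring‑A C–O bonds C7a–O and C5–OMe are removed together. The quinone monoketal goes back to a plain 1,3‑disubstituted arene by C–H borylation and iodine(III) oxidation in MeOH.
3. That arene comes from 1‑bromo‑3‑tert‑butoxybenzene and 3‑methylbutan‑2‑one. A Pd α‑arylation brings in the whole 3‑methyl‑2‑oxobutyl chain, and OtBu is the future 6‑OH.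
4. Ring order: both benzene rings are bought. Ring A is dearomatised to the ketal and rearomatised in the coupling. The furan then closes by C–O bond formation, and deprotection follows in the same flask.

Assumption: the SMILES has no stereocentre and no stereogenic double bond, so moracin Q is achiral and no enantiocontrol is needed.

**Step 1**
Reactants: 1 1-bromo-3-(tert-butoxy)benzene; 2 3-methylbutan-2-one
Product: 3 1-[3-(tert-butoxy)phenyl]-3-methylbutan-2-one
Conditions: Pd2(dba)3 (1 mol %), rac-BINAP (2.4 mol %), NaOtBu (1.3 equiv), 2 (1.5 equiv), THF, 70 °C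
Reagents that add atoms: none
Why: Pd-catalysed ketone α-arylation (Buchwald–Hartwig type) of this ketone occurs at the unhindered CH3 rather than the isopropyl CH, the product is stored as its enolate so diarylation stays low, and the aryl tert-butyl ether is inert to alkoxide.

**Step 2**
Reactants: 3 1-[3-(tert-butoxy)phenyl]-3-methylbutan-2-one
Product: 7 3-(tert-butoxy)-4,4-dimethoxy-5-(3-methyl-2-oxobutyl)cyclohexa-2,5-dien-1-one, via aryl pinacol boronate 4 (not isolated), via phenol 5 (not isolated), via 4-methoxyphenol 6 (not isolated)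
Conditions: [Ir(OMe)(cod)]2 (1.5 mol %), dtbpy (3 mol %), B2pin2 (1.0 equiv), MTBE, 60 °C; evaporate; then PhI(OAc)2 (4.5 equiv, portionwise), NaHCO3, H2O (3 equiv), MeOH, 0 °C → rt
Reagents that add atoms: bis(pinacolato)diboron CC1(C)OB(OC1(C)C)B1OC(C)(C)C(C)(C)O1 (Bpin of 4 only); water O; methanol CO
Why: Proposed new method: sterically controlled Ir C–H borylation (known) takes the only C–H without an ortho neighbour, and the crude ArBpin is then carried by a single I(III) reagent through three C–O bond formations – PhI(OH)OAc/PhIO formed under bicarbonate binds the boron, the aryl group shifts from B to O with loss of PhI (the same 1,2-shift as with peroxides or amine N-oxides), ArO–Bpin passes its aryloxide to a second I(III) centre and MeOH attacks the para carbon (activated by the ortho OtBu and leading to the stable cross-conjugated vinylogous ester), and a third I(III) converts 4-methoxyphenol 6 into the ketal; the closest known reaction types are the I(III)- or Oxone-mediated ipso-hydroxylation of arylboron compounds and the PhI(OAc)2/MeOH oxidation of para-unsubstituted phenols to p-quinone monoketals, whereas the direct ArBpin (net Ar–H) to quinone monoketal conversion has not been described.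

**Step 3**
Reactants: 8 1-(3,5-dihydroxyphenyl)ethan-1-one
Product: 9 1-[3,5-bis(trimethylsilyloxy)phenyl]-1-(trimethylsilyloxy)ethene
Conditions: TMSOTf (3.5 equiv), Et3N (4 equiv), CH2Cl2, 0 °C → rt; pentane extraction, Kugelrohr
Reagents that add atoms: trimethylsilyl trifluoromethanesulfonate C[Si](C)(C)OS(=O)(=O)C(F)(F)F
Why: Soft enolisation with TMSOTf/Et3N silylates both phenols and traps the only possible enol of the methyl ketone (silyl enol ether formation).

**Step 4**
Reactants: 7 3-(tert-butoxy)-4,4-dimethoxy-5-(3-methyl-2-oxobutyl)cyclohexa-2,5-dien-1-one; 9 1-[3,5-bis(trimethylsilyloxy)phenyl]-1-(trimethylsilyloxy)ethene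
Product: 12 moracin Q 1-[2-(3,5-dihydroxyphenyl)-6-hydroxy-5-methoxy-1-benzofuran-4-yl]-3-methylbutan-2-one, via o-hydroxybenzyl aryl ketone 10 (not isolated), via protected benzofuran 11 (not isolated)
Conditions: 9 (1.5 equiv), TMSOTf (0.3 equiv), CH2Cl2, −78 → −20 °C; then TFA–CH2Cl2 1:1, H2O (5 equiv), anisole (10 equiv), 0 °C → rt
Reagents that add atoms: none
Why: TMSOTf ionises the ketal to a 4-methoxyphenoxenium-type cation whose OtBu flank is switched off as a vinylogous ester, so the enol silane adds SN2′ only at the ring CH next to the side chain and rearomatisation gives 10 (acid-promoted formal [3+2] coupling of a p-quinone monoketal with an enol ether), after which the phenol OH closes the furan C–O bond by cyclodehydration and TFA cleaves the tert-butyl and TMS ethers (every ring position open to t-Bu+ is doubly flanked, and anisole scavenges the rest).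

**Compound list**
1 | 1-bromo-3-(tert-butoxy)benzene | CC(C)(C)Oc1cccc(Br)c1 | starting material
2 | 3-methylbutan-2-one | CC(=O)C(C)C | starting material
3 | 1-[3-(tert-butoxy)phenyl]-3-methylbutan-2-one | CC(C)C(=O)Cc1cccc(OC(C)(C)C)c1 | intermediate
4 | 1-[3-(tert-butoxy)-5-(4,4,5,5-tetramethyl-1,3,2-dioxaborolan-2-yl)phenyl]-3-methylbutan-2-one | CC(C)C(=O)Cc1cc(OC(C)(C)C)cc(B2OC(C)(C)C(C)(C)O2)c1 | intermediate
5 | 1-[3-(tert-butoxy)-5-hydroxyphenyl]-3-methylbutan-2-one | CC(C)C(=O)Cc1cc(O)cc(OC(C)(C)C)c1 | intermediate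
6 | 1-[3-(tert-butoxy)-5-hydroxy-2-methoxyphenyl]-3-methylbutan-2-one | COc1c(CC(=O)C(C)C)cc(O)cc1OC(C)(C)C | intermediate
7 | 3-(tert-butoxy)-4,4-dimethoxy-5-(3-methyl-2-oxobutyl)cyclohexa-2,5-dien-1-one | COC1(OC)C(CC(=O)C(C)C)=CC(=O)C=C1OC(C)(C)C | intermediate
8 | 1-(3,5-dihydroxyphenyl)ethan-1-one (3,5-dihydroxyacetophenone) | CC(=O)c1cc(O)cc(O)c1 | starting material
9 | 1-[3,5-bis(trimethylsilyloxy)phenyl]-1-(trimethylsilyloxy)ethene | C=C(O[Si](C)(C)C)c1cc(O[Si](C)(C)C)cc(O[Si](C)(C)C)c1 | intermediate
10 | 1-{3-(tert-butoxy)-5-hydroxy-2-methoxy-6-[2-oxo-2-(3,5-bis(trimethylsilyloxy)phenyl)ethyl]phenyl}-3-methylbutan-2-one | COc1c(OC(C)(C)C)cc(O)c(CC(=O)c2cc(O[Si](C)(C)C)cc(O[Si](C)(C)C)c2)c1CC(=O)C(C)C | intermediate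
11 | 1-{6-(tert-butoxy)-5-methoxy-2-[3,5-bis(trimethylsilyloxy)phenyl]-1-benzofuran-4-yl}-3-methylbutan-2-one | COc1c(OC(C)(C)C)cc2oc(-c3cc(O[Si](C)(C)C)cc(O[Si](C)(C)C)c3)cc2c1CC(=O)C(C)C | intermediate
12 | moracin Q, 1-[2-(3,5-dihydroxyphenyl)-6-hydroxy-5-methoxy-1-benzofuran-4-yl]-3-methylbutan-2-one (achiral) | COc1c(O)cc2oc(-c3cc(O)cc(O)c3)cc2c1CC(=O)C(C)C | target

**Total step count:** 4
**Longest linear sequence:** 3 steps (1 → 3 → 7 → 12)

**Three steps most likely to fail**

**Step 2 (the proposed new step).**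
- Risks:
  - B→O transfer from a pinacol ester to I(III) may be slow.
  - Liberated pinacol may consume oxidant.
  - The enolisable benzylic ketone may be α‑oxidised.
  - The ketone carbonyl may trap the phenoxenium ion.
  - MeOH may attack ortho instead of para.
- Fallback (known chemistry, one extra step), from 3 back to 7. The same Ir borylation gives 4, which is oxidised in the same pot with Oxone in acetone–water (the established C–H borylation/oxidation phenol synthesis), and phenol 5 is isolated. In a separate reaction, 5 is treated with PhI(OAc)2 (2.1 equiv) in MeOH at 0 °C (the established phenol to p‑quinone monoketal oxidation) and passes through 6 to 7. No compound outside the list is made.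

**Step 4.**
- Risks:
  - The ring CH that must be attacked is flanked by the side chain.
  - The tert‑butyl vinylogous ester may be lost early.
  - The enol silane may add at the ketal carbon or be protodesilylated.
- Fallback, from 7 back to 12, closing the furan by alkyne hydroalkoxylation instead. Zn/AcOH reduces 7 to methoxyphenol 6. NIS (cat. TsOH, MeCN, 0 °C) iodinates ortho to OH and para to OtBu, giving 1-[3-(tert-butoxy)-5-hydroxy-6-iodo-2-methoxyphenyl]-3-methylbutan-2-one F1. Commercial 3,5‑dihydroxybenzaldehyde and the Ohira–Bestmann reagent (K2CO3, MeOH) give 5-ethynylbenzene-1,3-diol F2. PdCl2(PPh3)2/CuI/Et3N in DMF couples F1 with F2 to 1-{3-(tert-butoxy)-6-[(3,5-dihydroxyphenyl)ethynyl]-5-hydroxy-2-methoxyphenyl}-3-methylbutan-2-one F3. On warming to 60–80 °C this closes 5‑endo‑dig to 1-[6-(tert-butoxy)-2-(3,5-dihydroxyphenyl)-5-methoxy-1-benzofuran-4-yl]-3-methylbutan-2-one F4. TFA/anisole then gives 12.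

**Step 1.**
- Risks:
  - Diarylation at the newly acidic benzylic CH2.
  - Aldol self‑condensation of 2.
- Fallback, from 1 back to 3, building the chain by epoxide opening and oxidation. Mg in THF converts 1 into [3-(tert-butoxy)phenyl]magnesium bromide F5. CuI (10 mol %) catalysed opening of commercial 2‑isopropyloxirane at its CH2 gives racemic 1-[3-(tert-butoxy)phenyl]-3-methylbutan-2-ol F6. Dess–Martin oxidation gives 3.

**Further compounds**
F0 | step 2 | none | none
F1 | step 4 | 1-[3-(tert-butoxy)-5-hydroxy-6-iodo-2-methoxyphenyl]-3-methylbutan-2-one | COc1c(OC(C)(C)C)cc(O)c(I)c1CC(=O)C(C)C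
F2 | step 4 | 5-ethynylbenzene-1,3-diol | C#Cc1cc(O)cc(O)c1
F3 | step 4 | 1-{3-(tert-butoxy)-6-[(3,5-dihydroxyphenyl)ethynyl]-5-hydroxy-2-methoxyphenyl}-3-methylbutan-2-one | COc1c(OC(C)(C)C)cc(O)c(C#Cc2cc(O)cc(O)c2)c1CC(=O)C(C)C
F4 | step 4 | 1-[6-(tert-butoxy)-2-(3,5-dihydroxyphenyl)-5-methoxy-1-benzofuran-4-yl]-3-methylbutan-2-one | COc1c(OC(C)(C)C)cc2oc(-c3cc(O)cc(O)c3)cc2c1CC(=O)C(C)C
F5 | step 1 | [3-(tert-butoxy)phenyl]magnesium bromide | CC(C)(C)Oc1cccc([Mg]Br)c1
F6 | step 1 | 1-[3-(tert-butoxy)phenyl]-3-methylbutan-2-ol (racemic) | CC(C)C(O)Cc1cccc(OC(C)(C)C)c1
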